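Starting material is the limiting reagent, since c(starting material) of 0.30 M is less than c(reagent) of 0.360 M, so I kept my books in it: each mole ends as target, as quenched substrate, or unreacted.

in all of them: starting material 0.30 M; catalyst 12 mM
- elm: reagent 0.36 M; second substrate 0.15 M; protic impurity 0.090 M; run made earlier
- dawn: reagent 0.360 M; second substrate 0.150 M; protic impurity 0.0600 M; time 40 min
- dusk: reagent 0.360 M; second substrate 0.300 M; protic impurity 0.0600 M; time 40 min
- autumn: reagent 0.360 M; second substrate 0.600 M; protic impurity 0.0600 M; time 40 min
- summer: reagent 0.360 M; second substrate 1.20 M; protic impurity 0.0600 M; time 40 min
- noon: reagent 0.360 M; second substrate 2.50 M; protic impurity 0.0600 M; time 40 min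

elm run (percent of the starting material charged): time / min: target / % = 1.00: 2.4; 2.50: 5.6; 6.00: 12.1; 15.0: 24.4

(scatter of a reading: 0.5 percentage points)

- what was read earlier has a scatter of 0.5 percentage points, one standard deviation
- steps under discussion: starting material + reagent + catalyst -> catalyst + target; second substrate + reagent + catalyst -> catalyst + second product; starting material + protic impurity -> quenched substrate
- "hardly changes" means that all values lie within two and a half points (for a concentration: within two and a half percent of the largest)
- no earlier run changes the charge of protic impurity; that part of a forecast is a guess

- amount of target at the end, in percent of the starting material charged for dawn, dusk, autumn, summer, noon, in this order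
- how that number moves from the first to the last of them (falls all the way / falls, then rises / hardly changes / rises, then falls / rises all the way)

The ceiling of the first entry needed no kinetics, though how much of it was reached by the end was a question of rate. I called the impurity toll the share of the starting material that the protic impurity can take, one for one, c(protic impurity)/c(starting material), which is 20.0% for the charges of the row and was 30.0% in elm.

The first elm reading gave target forming at 0.0240 min⁻¹, as a fraction of the charge. Dividing by c(reagent) gave a reading of 0.0667 M⁻¹ min⁻¹, the rate constant with the catalyst folded in. With that figure, I expected the target fraction in elm to rise at 0.0166 min⁻¹ near 10.5 min if no impurity had acted, but the readings gave 0.0137 min⁻¹. Read as quenching, that shortfall meant 14.6% of the starting material had already gone, half of the elm toll. Because 40 min is longer than those 10.5 min, I entered the dawn toll in full as an estimate, though no earlier run changes the impurity charge.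

For the target entry I treated the remaining starting material as a simple decay. Holding the reagent at its charge gave 49.4%. But making that much target would use reagent, so its average over the run would be nearer 0.286 M. Putting this back in and going round once more gave 42.7%. The books closed with 37.3% of the starting material unreacted. Elm held a single charge of second substrate, so I could read no figure for its draw on the reagent. My number therefore stood for dawn, and I expected the row to fall from it by an amount I could not state.

The forecast gave 43%, 39%, 34%, 23% and 13%, a row that falls all the way, on the ground that “More second substrate strips the reagent faster.”

The flasks gave 45.8%, 45.5%, 44.9%, 43.7% and 41.2%: the row falls all the way.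

    starting material + reagent + catalyst → catalyst + target (k = 0.100 M⁻² s⁻¹)
    second substrate + reagent + catalyst → catalyst + second product (k = 0.00540 M⁻² s⁻¹)
    starting material + protic impurity → quenched substrate (k = 0.00760 M⁻¹ s⁻¹)

In dawn at 40.0 min, quenched substrate stood at 19.1% against the toll of 20.0%, with target at 45.8% and starting material at 35.1% closing the books. At the start of dawn, reagent went 37 times faster into target than into second product, and at the end still 14 times faster. Noon, charged with 2.50 M of second substrate, showed quenched substrate at 19.2% against that toll, second product at 0.0878 M, reagent at 41.3% of its charge, starting material at 39.6% and target at 41.2%.

Readings and results are calculated on assumed constants; the scatter is artificial.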